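**Retrosynthetic overview**
- The tetronic acid is the only ring built, and it is closed last: a propionate unit is added to an α-hydroxy ester, and the resulting 4-hydroxy-2-methyl-3-oxo ester lactonises (ring O onto the ester C=O), the closure presumed for the oxidised tail isoprene unit in the sponge.
- The furan is bought as 3-bromofuran and joined by B-alkyl Suzuki coupling; the E,E-diene comes from an alkenyl–alkenyl Suzuki coupling (boronate from cross-metathesis, iodide from alkyne carboalumination).
- The ring stereocentre (R) and the ring-CH2–C(Me)= bond come from opening methyl (R)-glycidate with a Z-alkenyl copper reagent.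
- The Z-trisubstituted alkene comes from a Zhao–Wittig iodo-olefination; the side-chain (S)-methyl centre comes from (S)-β-citronellene by selective ozonolysis.
- Ring order: furan (purchased), then tetronic acid (final step).

Assumption: the tetronic acid is taken to arise in nature from the tail isoprene unit, oxidised to a 4-hydroxy-2-methyl-3-oxoacyl end that lactonises; (S)-β-citronellene is taken to be the commercial (−)-enantiomer, and the SMILES given is the one meant.

**Route**

Step 1
Reactants: 1 (S)-β-citronellene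
Product: 3 (4S)-4-methylhex-5-enal, via secondary ozonide 2 (not isolated)
Conditions: O3 (1 equiv, Sudan III end point), CH2Cl2, −78 °C; then Me2S, −78 °C → rt
Reagents that add atoms: ozone, [O-][O+]=O
Why: Ozonolysis with one equivalent of ozone cleaves the electron-rich trisubstituted alkene much faster than the monosubstituted vinyl group, and the (S)-methyl centre is not touched.

Step 2
Reactants: 3 (4S)-4-methylhex-5-enal; 4 ethyltriphenylphosphonium iodide
Product: 8 (3S,6Z)-7-iodo-3-methylocta-1,6-diene, via ethylidenetriphenylphosphorane 5 (not isolated), via (1-iodoethyl)triphenylphosphonium iodide 6 (not isolated), via (1-iodoethylidene)triphenylphosphorane 7 (not isolated)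
Conditions: 4, n-BuLi, THF, rt; I2, −78 °C; NaHMDS, −20 °C; then 3, −78 → −20 °C
Reagents that add atoms: iodine, II
Why: The Zhao–Wittig (Stork–Zhao type) olefination with the α-iodo ylide is kinetically controlled and places iodine cis to the aldehyde chain, so the later C–C bond at this carbon gives the Z-trisubstituted alkene of the target.

Step 3
Reactants: 8 (3S,6Z)-7-iodo-3-methylocta-1,6-diene; 9 methyl (R)-glycidate
Product: 12 methyl (2R,4Z,8S)-2-hydroxy-4,8-dimethyldeca-4,9-dienoate, via alkenyllithium 10 (not isolated), via alkenylmagnesium bromide 11 (not isolated)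
Conditions: t-BuLi (2 equiv), Et2O, −78 °C; MgBr2·OEt2; CuI (10 mol %), 9, THF, −40 → −20 °C; aq NH4Cl
Reagents that add atoms: none
Why: Iodine–lithium exchange and transmetallation keep the alkene geometry, and copper-catalysed Grignard opening of the glycidic ester occurs at the CH2 terminus, so the (R) carbinol centre (the future ring stereocentre) is carried over unchanged from the chiral pool.

Step 4
Reactants: 12 methyl (2R,4Z,8S)-2-hydroxy-4,8-dimethyldeca-4,9-dienoate; 13 vinylboronic acid pinacol ester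
Product: 14 methyl (2R,4Z,8S,9E)-2-hydroxy-4,8-dimethyl-10-(4,4,5,5-tetramethyl-1,3,2-dioxaborolan-2-yl)deca-4,9-dienoate
Conditions: 13 (3 equiv), Grubbs II (5 mol %), CH2Cl2, 40 °C
Reagents that add atoms: none
Why: Olefin cross-metathesis engages only the terminal vinyl group (the trisubstituted alkene is inert) and gives the E-alkenyl boronate, favoured by the allylic branch.

Step 5
Reactants: 15 pent-1-en-4-yne
Product: 17 (1E)-1-iodo-2-methylpenta-1,4-diene, via alkenylalane 16 (not isolated)
Conditions: Me3Al, Cp2ZrCl2 (20 mol %), CH2Cl2, 0 °C → rt; then I2, THF, −30 → 0 °C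
Reagents that add atoms: trimethylaluminium, C[Al](C)C; iodine, II
Why: Negishi zirconium-catalysed carboalumination adds Me and Al syn across the terminal alkyne (Me to the internal carbon), and iodinolysis with retention gives the E-trisubstituted iodide while the isolated alkene is left alone.

Step 6
Reactants: 14 alkenyl boronate from step 4; 17 (1E)-1-iodo-2-methylpenta-1,4-diene
Product: 18 methyl (2R,4Z,8S,9E,11E)-2-hydroxy-4,8,12-trimethylpentadeca-4,9,11,14-tetraenoate
Conditions: Pd(dppf)Cl2 (5 mol %), aq K3PO4, DMF, rt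
Reagents that add atoms: none
Why: Suzuki–Miyaura alkenyl–alkenyl coupling proceeds with retention at both partners and so gives the E,E-diene next to the untouched (S)-methyl centre, under conditions mild enough for the hydroxy ester.

Step 7
Reactants: 18 tetraene hydroxy ester from step 6; 19 3-bromofuran
Product: 21 methyl (2R,4Z,8S,9E,11E)-15-(furan-3-yl)-2-hydroxy-4,8,12-trimethylpentadeca-4,9,11-trienoate, via B-alkyl-9-BBN adduct 20 (not isolated)
Conditions: 9-BBN (2.3 equiv), THF, 0 °C → rt; then 19, Pd(dppf)Cl2 (5 mol %), AsPh3, Cs2CO3, DMF/H2O, rt → 40 °C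
Reagents that add atoms: none
Why: 9-BBN hydroborates only the monosubstituted terminal alkene (anti-Markovnikov; one further equivalent is consumed by the OH), and the B-alkyl Suzuki–Miyaura coupling then joins the primary carbon to C3 of the furan.

Step 8
Reactants: 21 furyl hydroxy ester from step 7; 22 methyl propanoate
Product: 25 episarcotin A, via methyl propanoate lithium enolate 23 (not isolated), via 4-hydroxy-3-oxo ester 24 (not isolated)
Conditions: 21, LiHMDS (1 equiv), THF, −78 °C; add to 22/LDA (3 equiv), −78 → −20 °C; then 1 M HCl, THF, rt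
Reagents that add atoms: none
Why: A crossed Claisen condensation of the propionate enolate on the α-oxido ester gives the 4-hydroxy-2-methyl-3-oxo ester, which on acidification lactonises (5-exo-trig O-acylation) to the tetronic acid on the unprotected polyene, and the ring stereocentre stays (R) because the ester enolate is too weak a base to enolise the α-oxido ester.

**Compound list**

1 | (S)-β-citronellene [(3S)-3,7-dimethylocta-1,6-diene] | CC(C)=CCC[C@H](C)C=C | starting material
2 | 3,3-dimethyl-5-[(3S)-3-methylpent-4-en-1-yl]-1,2,4-trioxolane (secondary ozonide) | CC1(C)OOC(CC[C@H](C)C=C)O1 | intermediate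
3 | (4S)-4-methylhex-5-enal | O=CCC[C@H](C)C=C | intermediate
4 | ethyltriphenylphosphonium iodide | CC[P+](c1ccccc1)(c1ccccc1)c1ccccc1.[I-] | starting material
5 | ethylidenetriphenylphosphorane | CC=P(c1ccccc1)(c1ccccc1)c1ccccc1 | intermediate
6 | (1-iodoethyl)triphenylphosphonium iodide | CC(I)[P+](c1ccccc1)(c1ccccc1)c1ccccc1.[I-] | intermediate
7 | (1-iodoethylidene)triphenylphosphorane | CC(I)=P(c1ccccc1)(c1ccccc1)c1ccccc1 | intermediate
8 | (3S,6Z)-7-iodo-3-methylocta-1,6-diene | C/C(I)=C/CC[C@H](C)C=C | intermediate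
9 | methyl (R)-glycidate [methyl (2R)-oxirane-2-carboxylate] | COC(=O)[C@H]1CO1 | starting material
10 | [(6S)-6-methylocta-2,7-dien-2-yl]lithium (Li cis to the chain) | C/C([Li])=C/CC[C@H](C)C=C | intermediate
11 | [(6S)-6-methylocta-2,7-dien-2-yl]magnesium bromide (Mg cis to the chain) | C/C([Mg]Br)=C/CC[C@H](C)C=C | intermediate
12 | methyl (2R,4Z,8S)-2-hydroxy-4,8-dimethyldeca-4,9-dienoate | COC(=O)[C@H](O)C/C(C)=C\CC[C@H](C)C=C | intermediate
13 | vinylboronic acid pinacol ester (4,4,5,5-tetramethyl-2-vinyl-1,3,2-dioxaborolane) | C=CB1OC(C)(C)C(C)(C)O1 | starting material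
14 | methyl (2R,4Z,8S,9E)-2-hydroxy-4,8-dimethyl-10-(4,4,5,5-tetramethyl-1,3,2-dioxaborolan-2-yl)deca-4,9-dienoate | COC(=O)[C@H](O)C/C(C)=C\CC[C@H](C)/C=C/B1OC(C)(C)C(C)(C)O1 | intermediate
15 | pent-1-en-4-yne | C=CCC#C | starting material
16 | dimethyl[(1E)-2-methylpenta-1,4-dien-1-yl]alane | C=CC/C(C)=C/[Al](C)C | intermediate
17 | (1E)-1-iodo-2-methylpenta-1,4-diene | C=CC/C(C)=C/I | intermediate
18 | methyl (2R,4Z,8S,9E,11E)-2-hydroxy-4,8,12-trimethylpentadeca-4,9,11,14-tetraenoate | COC(=O)[C@H](O)C/C(C)=C\CC[C@H](C)/C=C/C=C(\C)CC=C | intermediate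
19 | 3-bromofuran | Brc1ccoc1 | starting material
20 | methyl (2R,4Z,8S,9E,11E)-15-(9-borabicyclo[3.3.1]nonan-9-yl)-2-[(9-borabicyclo[3.3.1]nonan-9-yl)oxy]-4,8,12-trimethylpentadeca-4,9,11-trienoate | COC(=O)[C@H](OB1C2CCCC1CCC2)C/C(C)=C\CC[C@H](C)/C=C/C=C(\C)CCCB1C2CCCC1CCC2 | intermediate
21 | methyl (2R,4Z,8S,9E,11E)-15-(furan-3-yl)-2-hydroxy-4,8,12-trimethylpentadeca-4,9,11-trienoate | COC(=O)[C@H](O)C/C(C)=C\CC[C@H](C)/C=C/C=C(\C)CCCc1ccoc1 | intermediate
22 | methyl propanoate | CCC(=O)OC | starting material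
23 | methyl propanoate lithium enolate | CC=C(OC)O[Li] | intermediate
24 | methyl (4R,6Z,10S,11E,13E)-17-(furan-3-yl)-4-hydroxy-2,6,10,14-tetramethyl-3-oxoheptadeca-6,11,13-trienoate (both C2 epimers) | COC(=O)C(C)C(=O)[C@H](O)C/C(C)=C\CC[C@H](C)/C=C/C=C(\C)CCCc1ccoc1 | intermediate
25 | episarcotin A, (5R)-5-[(2Z,6S,7E,9E)-13-(furan-3-yl)-2,6,10-trimethyltrideca-2,7,9-trien-1-yl]-4-hydroxy-3-methylfuran-2(5H)-one | CC1=C(O)[C@@H](C/C(C)=C\CC[C@H](C)/C=C/C=C(\C)CCCc2ccoc2)OC1=O | target

**Step count**
Total steps: 8. Longest linear sequence: 7 (steps 1, 2, 3, 4, 6, 7, 8); step 5 makes the side fragment.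

**Steps most likely to fail, with fallbacks**

Step 8 (Claisen–lactonisation on the unprotected α-hydroxy ester). The risk is a sluggish Claisen on the α-oxido ester or self-condensation of the enolate. The fallback closes the ring through carbon instead of oxygen. It sets out from 21: acylation with propanoyl chloride, pyridine and DMAP gives methyl (2R,4Z,8S,9E,11E)-15-(furan-3-yl)-4,8,12-trimethyl-2-(propanoyloxy)pentadeca-4,9,11-trienoate F10. LiHMDS (2.2 equiv, THF, −78 → 0 °C) then effects a Dieckmann cyclisation (propanoate enolate onto the methyl ester) and comes back to the route at 25.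

Step 7 (site-selective hydroboration and B-alkyl Suzuki next to a base-labile hydroxy ester). The risk is hydroboration of the diene or ester hydrolysis. The fallback puts the furan on the side fragment before the diene is made; it sets out from 14 and comes back at 21.
- Zinc insertion (Zn, LiCl, THF) into commercial (5-iodopent-1-yn-1-yl)trimethylsilane gives [5-(trimethylsilyl)pent-4-yn-1-yl]zinc iodide F5.
- Negishi coupling of F5 with 19 (Pd(OAc)2/SPhos) gives 3-[5-(trimethylsilyl)pent-4-yn-1-yl]furan F6.
- K2CO3/MeOH gives 3-(pent-4-yn-1-yl)furan F7.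
- Me3Al/Cp2ZrCl2 gives [(1E)-5-(furan-3-yl)-2-methylpent-1-en-1-yl]dimethylalane F8, and iodine then gives 3-[(4E)-5-iodo-4-methylpent-4-en-1-yl]furan F9.
- Suzuki coupling of F9 with 14 under the step 6 conditions gives 21 directly.

Step 2 (Zhao–Wittig; yields and Z:E are often moderate). The fallback builds the iodoalkene by alkyne hydroalumination instead of olefination; it sets out from 3 and comes back at 8.
- Ohira–Bestmann homologation (dimethyl (1-diazo-2-oxopropyl)phosphonate, K2CO3, MeOH) gives (3S)-3-methylhept-1-en-6-yne F1.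
- n-BuLi then TMSCl gives trimethyl[(5S)-5-methylhept-6-en-1-yn-1-yl]silane F2.
- i-Bu2AlH in Et2O/heptane adds syn with Al geminal to Si, giving diisobutyl[(1Z,5S)-5-methyl-1-(trimethylsilyl)hepta-1,6-dien-1-yl]alane F3.
- MeLi then MeI methylates F3 with retention to trimethyl[(2Z,6S)-6-methylocta-2,7-dien-2-yl]silane F4.
- NIS in MeCN (ipso-iododesilylation with retention) gives 8.

**Further compounds**

F1 | step 2 | (3S)-3-methylhept-1-en-6-yne | C#CCC[C@H](C)C=C
F2 | step 2 | trimethyl[(5S)-5-methylhept-6-en-1-yn-1-yl]silane | C[Si](C)(C)C#CCC[C@H](C)C=C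
F3 | step 2 | diisobutyl[(1Z,5S)-5-methyl-1-(trimethylsilyl)hepta-1,6-dien-1-yl]alane | CC(C)C[Al](CC(C)C)/C([Si](C)(C)C)=C/CC[C@H](C)C=C
F4 | step 2 | trimethyl[(2Z,6S)-6-methylocta-2,7-dien-2-yl]silane | C/C([Si](C)(C)C)=C/CC[C@H](C)C=C
F5 | step 7 | [5-(trimethylsilyl)pent-4-yn-1-yl]zinc iodide | C[Si](C)(C)C#CCCC[Zn]I
F6 | step 7 | 3-[5-(trimethylsilyl)pent-4-yn-1-yl]furan | C[Si](C)(C)C#CCCCc1ccoc1
F7 | step 7 | 3-(pent-4-yn-1-yl)furan | C#CCCCc1ccoc1
F8 | step 7 | [(1E)-5-(furan-3-yl)-2-methylpent-1-en-1-yl]dimethylalane | C[Al](C)/C=C(\C)CCCc1ccoc1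
F9 | step 7 | 3-[(4E)-5-iodo-4-methylpent-4-en-1-yl]furan | I/C=C(\C)CCCc1ccoc1
F10 | step 8 | methyl (2R,4Z,8S,9E,11E)-15-(furan-3-yl)-4,8,12-trimethyl-2-(propanoyloxy)pentadeca-4,9,11-trienoate | COC(=O)[C@H](OC(=O)CC)C/C(C)=C\CC[C@H](C)/C=C/C=C(\C)CCCc1ccoc1
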